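**Plan**
1. Cuts: (a) the C3–C1' aryl–aryl bond of the isoflavone (Suzuki–Miyaura), giving 3-iodochromone 25 and chromenyl boronate 15; (b) in the 2H-pyran ring fused to ring B, the aryl C8a–O1 bond and the C3=C4 double bond, giving phosphonium salt 6 (carries C4 and the C–F carbon) and α-silyloxy aldehyde 10 (carries O1, C2 with both methyls, C3); (c) in rings A/C, the pyrone O1–C2 and C2–C3 bonds (enaminone iodocyclisation) and the C6–side-chain bond (Sonogashira).
2. Enabling feature: in ring B the pyran carbon C4 is benzylic and sits ortho to the ring carbon that carries the pyran oxygen. An ortho-fluorobenzylide (nucleophilic ylide carbon, electrophilic C–F carbon) is therefore the exact complement of O=CH–CMe2–O–Si (electrophilic CHO, latent alkoxide), and the cis C3=C4 bond holds the alkoxide beside the C–F carbon.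
3. Forward order: pyran ring on the B-ring block in one flask (step 8), then borylation; ring A by iodination ortho to its one free phenol (fixes C-6), Sonogashira coupling, hydrogenation/debenzylation and γ-pyrone closure through the only free ortho hydroxyl; then biaryl union and removal of three MOM groups.
4. Stereochemistry: the target has no stereocentre. Its one stereo-element, the cis ring olefin, comes from the Z-selective Wittig stage and is locked by ring closure.

Key step: step 8

Remark: compounds 1, 7, 16 and 20 are taken as catalogue chemicals; nothing else is assumed.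

Step 1
Reactants: 1 2-fluoro-4-hydroxybenzaldehyde
Product: 2 5-bromo-2-fluoro-4-hydroxybenzaldehyde
Conditions: NBS, MeCN, 0 °C to rt
Reagents that add atoms: N-bromosuccinimide, O=C1CCC(=O)N1Br
Why: Electrophilic aromatic bromination of the phenol should go ortho to the hydroxyl at C-5 (para to fluorine, less crowded than C-3 between F and OH), the para position being blocked by the formyl group.

Step 2
Reactants: 2 5-bromo-2-fluoro-4-hydroxybenzaldehyde
Product: 3 5-bromo-2-fluoro-4-(methoxymethoxy)benzaldehyde
Conditions: MOMCl, i-Pr2NEt, CH2Cl2, 0 °C to rt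
Reagents that add atoms: chloromethyl methyl ether, COCCl
Why: O-alkylation of the acidic phenol (MOM protection) should give an acetal that is stable to the hydride, ylide, alkoxide and fluoride used later.

Step 3
Reactants: 3 5-bromo-2-fluoro-4-(methoxymethoxy)benzaldehyde
Product: 4 [5-bromo-2-fluoro-4-(methoxymethoxy)phenyl]methanol
Conditions: NaBH4, MeOH, 0 °C
Reagents that add atoms: none
Why: Chemoselective borohydride reduction of the aldehyde should leave the aryl halides and the MOM acetal untouched.

Step 4
Reactants: 4 [5-bromo-2-fluoro-4-(methoxymethoxy)phenyl]methanol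
Product: 5 1-bromo-5-(bromomethyl)-4-fluoro-2-(methoxymethoxy)benzene
Conditions: CBr4, PPh3, CH2Cl2, 0 °C
Reagents that add atoms: carbon tetrabromide, BrC(Br)(Br)Br
Why: The Appel reaction should convert the benzylic alcohol into the bromide under neutral conditions that spare the MOM acetal.

Step 5
Reactants: 5 1-bromo-5-(bromomethyl)-4-fluoro-2-(methoxymethoxy)benzene
Product: 6 {[5-bromo-2-fluoro-4-(methoxymethoxy)phenyl]methyl}triphenylphosphonium bromide
Conditions: PPh3, toluene, 80 °C
Reagents that add atoms: triphenylphosphine, c1ccc(cc1)P(c1ccccc1)c1ccccc1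
Why: SN2 quaternisation of triphenylphosphine by the reactive benzylic bromide should give the phosphonium salt, which precipitates from toluene.

Step 6
Reactants: 7 2-methylbut-3-en-2-ol
Product: 8 triethyl[(2-methylbut-3-en-2-yl)oxy]silane
Conditions: TESOTf, 2,6-lutidine, CH2Cl2, 0 °C
Reagents that add atoms: triethylsilyl trifluoromethanesulfonate, CC[Si](CC)(CC)OS(=O)(=O)C(F)(F)F
Why: Silylation of the tertiary allylic alcohol with the silyl triflate and a hindered pyridine base should mask the oxygen as an ether that fluoride can open later.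

Step 7
Reactants: 8 triethyl[(2-methylbut-3-en-2-yl)oxy]silane
Product: 10 2-methyl-2-[(triethylsilyl)oxy]propanal, via secondary ozonide 9 (not isolated)
Conditions: O3, CH2Cl2, −78 °C; then PPh3, −78 °C to rt
Reagents that add atoms: ozone, [O-][O+]=O
Why: Ozonolysis with reductive work-up should cleave the terminal vinyl group to the non-enolisable α-silyloxy aldehyde.

Step 8
Reactants: 6 {[5-bromo-2-fluoro-4-(methoxymethoxy)phenyl]methyl}triphenylphosphonium bromide; 10 2-methyl-2-[(triethylsilyl)oxy]propanal
Product: 14 6-bromo-7-(methoxymethoxy)-2,2-dimethyl-2H-chromene, via benzylic phosphonium ylide 11 (not isolated), via Z-styrene silyl ether 12 (not isolated), via caesium tert-alkoxide 13 (not isolated)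
Conditions: KHMDS (1.0 equiv), THF, −78 to 0 °C; then 10, −78 °C to rt; then CsF, 18-crown-6, DMF, 90 °C
Reagents that add atoms: none
Why: Deprotonation of 6 gives the semi-stabilised benzylide 11, which should react with aldehyde 10 in a kinetically controlled, lithium-free Wittig olefination ([2+2] to the cis-oxaphosphetane, then syn cycloreversion) to give Z-styrene 12 and so form the C3=C4 bond; fluoride then removes the triethylsilyl group, and the caesium tert-alkoxide 13, held by the cis double bond beside the C–F carbon, should close the pyran ring by intramolecular nucleophilic aromatic substitution (addition to the fluorinated carbon, loss of fluoride), which forms the aryl C–O bond. The closest known reaction types are the Wittig olefination of benzylides and the alkoxide SNAr ring closure of unactivated ortho-fluoroaryl alkanols to chromans, run here in one flask as a formal [3+3] annulation. The one ring that closes, the 2H-pyran, closes in a formally 6-exo-trig mode by ipso attack of oxygen on the C–F carbon, the negative charge of the σ-adduct being taken up by the arene outside the new ring. No stereocentre is formed; the only stereo-element is the ring olefin, whose Z geometry is needed for closure and should be favoured by the ortho-fluoro benzylide, the α-quaternary α-oxygenated aldehyde and the potassium (salt-free) conditions, and only the Z isomer can reach the C–F carbon. Regiochemistry is fixed by the substrate: fluorine sits only on the carbon ortho to the benzylic carbon, so only the linear pyran can form; the bromine para to fluorine assists the substitution and is itself not displaced; and should HF be lost across the C–H that lies between F and OMOM, the tethered alkoxide would still add to the same aryne carbon, the one remote from the OMOM group.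

Step 9
Reactants: 14 6-bromo-7-(methoxymethoxy)-2,2-dimethyl-2H-chromene
Product: 15 2-[7-(methoxymethoxy)-2,2-dimethyl-2H-chromen-6-yl]-4,4,5,5-tetramethyl-1,3,2-dioxaborolane
Conditions: B2pin2, Pd(dppf)Cl2 (cat.), KOAc, 1,4-dioxane, 90 °C
Reagents that add atoms: bis(pinacolato)diboron, CC1(C)OB(OC1(C)C)B1OC(C)(C)C(C)(C)O1
Why: Miyaura borylation of the aryl bromide should tolerate the chromene olefin and the MOM acetal.

Step 10
Reactants: 16 1-(2,4,6-trihydroxyphenyl)ethan-1-one
Product: 17 1-[2,4-bis(benzyloxy)-6-hydroxyphenyl]ethan-1-one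
Conditions: BnBr (2.1 equiv), K2CO3, DMF, rt
Reagents that add atoms: benzyl bromide, BrCc1ccccc1
Why: Williamson O-benzylation should alkylate the para hydroxyl and one ortho hydroxyl, the second ortho hydroxyl being held back by its hydrogen bond to the ketone.

Step 11
Reactants: 17 1-[2,4-bis(benzyloxy)-6-hydroxyphenyl]ethan-1-one
Product: 18 1-[4,6-bis(benzyloxy)-2-hydroxy-3-iodophenyl]ethan-1-one
Conditions: NIS, TFA (cat.), MeCN, rt
Reagents that add atoms: N-iodosuccinimide, O=C1CCC(=O)N1I
Why: Electrophilic aromatic iodination should occur ortho to the single free hydroxyl at the less crowded open position (the other lies between two benzyloxy groups), which fixes the later C-6 site of the side chain.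

Step 12
Reactants: 18 1-[4,6-bis(benzyloxy)-2-hydroxy-3-iodophenyl]ethan-1-one
Product: 19 1-[4,6-bis(benzyloxy)-3-iodo-2-(methoxymethoxy)phenyl]ethan-1-one
Conditions: MOMCl, K2CO3, acetone, reflux
Reagents that add atoms: chloromethyl methyl ether, COCCl
Why: O-alkylation of the phenoxide (MOM protection) should mask the hydroxyl next to iodine, so that it can close neither a furan nor the pyrone ring, and sets it apart from the benzyl-protected oxygens.

Step 13
Reactants: 19 1-[4,6-bis(benzyloxy)-3-iodo-2-(methoxymethoxy)phenyl]ethan-1-one; 20 2-methylbut-3-yn-2-ol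
Product: 21 1-[4,6-bis(benzyloxy)-3-(3-hydroxy-3-methylbut-1-yn-1-yl)-2-(methoxymethoxy)phenyl]ethan-1-one
Conditions: Pd(PPh3)2Cl2 (cat.), CuI (cat.), Et3N, DMF, 70 °C
Reagents that add atoms: none
Why: Sonogashira coupling of the aryl iodide with the terminal alkyne should install the complete C5 side chain, no free ortho hydroxyl being present to divert the product to a benzofuran.

Step 14
Reactants: 21 1-[4,6-bis(benzyloxy)-3-(3-hydroxy-3-methylbut-1-yn-1-yl)-2-(methoxymethoxy)phenyl]ethan-1-one
Product: 22 1-[4,6-dihydroxy-3-(3-hydroxy-3-methylbutyl)-2-(methoxymethoxy)phenyl]ethan-1-one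
Conditions: H2 (1 atm), 10% Pd/C, EtOAc/MeOH, rt
Reagents that add atoms: none
Why: Heterogeneous hydrogenation should saturate the alkyne and hydrogenolyse both benzyl ethers in one operation, while the MOM acetal, the chelated aryl ketone and the non-benzylic tertiary alcohol persist.

Step 15
Reactants: 22 1-[4,6-dihydroxy-3-(3-hydroxy-3-methylbutyl)-2-(methoxymethoxy)phenyl]ethan-1-one
Product: 23 1-[6-hydroxy-3-(3-hydroxy-3-methylbutyl)-2,4-bis(methoxymethoxy)phenyl]ethan-1-one
Conditions: MOMCl (1.1 equiv), i-Pr2NEt, CH2Cl2, 0 °C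
Reagents that add atoms: chloromethyl methyl ether, COCCl
Why: Selective O-alkylation (MOM protection) should take the non-chelated 4-hydroxyl, the 6-hydroxyl being deactivated by its hydrogen bond to the ketone and the tertiary alcohol by hindrance.

Step 16
Reactants: 23 1-[6-hydroxy-3-(3-hydroxy-3-methylbutyl)-2,4-bis(methoxymethoxy)phenyl]ethan-1-one
Product: 24 (E)-3-(dimethylamino)-1-[6-hydroxy-3-(3-hydroxy-3-methylbutyl)-2,4-bis(methoxymethoxy)phenyl]prop-2-en-1-one
Conditions: DMF-DMA, toluene, 90 °C
Reagents that add atoms: N,N-dimethylformamide dimethyl acetal, COC(OC)N(C)C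
Why: Condensation of the methyl ketone with the amide acetal (enaminone formation) should add the one-carbon unit that becomes C-2 of the pyrone.

Step 17
Reactants: 24 (E)-3-(dimethylamino)-1-[6-hydroxy-3-(3-hydroxy-3-methylbutyl)-2,4-bis(methoxymethoxy)phenyl]prop-2-en-1-one
Product: 25 6-(3-hydroxy-3-methylbutyl)-3-iodo-5,7-bis(methoxymethoxy)-4H-chromen-4-one
Conditions: I2, CHCl3, rt
Reagents that add atoms: iodine, II
Why: Iodocyclisation of the ortho-hydroxyaryl enaminone (α-iodination, oxa-Michael closure by the only free phenol, loss of dimethylamine) should give the 3-iodochromone with the side chain at C-6 and no regioisomer.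

Step 18
Reactants: 25 6-(3-hydroxy-3-methylbutyl)-3-iodo-5,7-bis(methoxymethoxy)-4H-chromen-4-one; 15 2-[7-(methoxymethoxy)-2,2-dimethyl-2H-chromen-6-yl]-4,4,5,5-tetramethyl-1,3,2-dioxaborolane
Product: 26 6-(3-hydroxy-3-methylbutyl)-5,7-bis(methoxymethoxy)-3-[7-(methoxymethoxy)-2,2-dimethyl-2H-chromen-6-yl]-4H-chromen-4-one
Conditions: Pd(dppf)Cl2 (cat.), aq. Na2CO3, DME, 70 °C
Reagents that add atoms: none
Why: Suzuki–Miyaura coupling of the reactive α-iodoenone with the aryl boronate should form the C3–C1' bond of the isoflavone.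

Step 19
Reactants: 26 6-(3-hydroxy-3-methylbutyl)-5,7-bis(methoxymethoxy)-3-[7-(methoxymethoxy)-2,2-dimethyl-2H-chromen-6-yl]-4H-chromen-4-one
Product: 27 5,7-dihydroxy-3-(7-hydroxy-2,2-dimethyl-2H-chromen-6-yl)-6-(3-hydroxy-3-methylbutyl)-4H-chromen-4-one
Conditions: 3 M aq. HCl, MeOH/THF, 40 °C
Reagents that add atoms: none
Why: Acid-catalysed acetal exchange with methanol should remove the three aryl MOM groups under conditions mild enough to spare the tertiary alcohol and the 2H-chromene.

**Compound list**
1 | 2-fluoro-4-hydroxybenzaldehyde | O=Cc1ccc(O)cc1F | starting material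
2 | 5-bromo-2-fluoro-4-hydroxybenzaldehyde | O=Cc1cc(Br)c(O)cc1F | intermediate
3 | 5-bromo-2-fluoro-4-(methoxymethoxy)benzaldehyde | COCOc1cc(F)c(C=O)cc1Br | intermediate
4 | [5-bromo-2-fluoro-4-(methoxymethoxy)phenyl]methanol | COCOc1cc(F)c(CO)cc1Br | intermediate
5 | 1-bromo-5-(bromomethyl)-4-fluoro-2-(methoxymethoxy)benzene | COCOc1cc(F)c(CBr)cc1Br | intermediate
6 | {[5-bromo-2-fluoro-4-(methoxymethoxy)phenyl]methyl}triphenylphosphonium bromide | COCOc1cc(F)c(C[P+](c2ccccc2)(c2ccccc2)c2ccccc2)cc1Br.[Br-] | intermediate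
7 | 2-methylbut-3-en-2-ol | CC(C)(O)C=C | starting material
8 | triethyl[(2-methylbut-3-en-2-yl)oxy]silane | CC[Si](CC)(CC)OC(C)(C)C=C | intermediate
9 | 3-{2-[(triethylsilyl)oxy]propan-2-yl}-1,2,4-trioxolane | CC[Si](CC)(CC)OC(C)(C)C1OCOO1 | intermediate
10 | 2-methyl-2-[(triethylsilyl)oxy]propanal | CC[Si](CC)(CC)OC(C)(C)C=O | intermediate
11 | {[5-bromo-2-fluoro-4-(methoxymethoxy)phenyl]methylidene}triphenyl-λ5-phosphane | COCOc1cc(F)c(C=P(c2ccccc2)(c2ccccc2)c2ccccc2)cc1Br | intermediate
12 | (Z)-{[4-(5-bromo-2-fluoro-4-(methoxymethoxy)phenyl)-2-methylbut-3-en-2-yl]oxy}triethylsilane | CC[Si](CC)(CC)OC(C)(C)/C=C\c1cc(Br)c(OCOC)cc1F | intermediate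
13 | caesium (Z)-4-[5-bromo-2-fluoro-4-(methoxymethoxy)phenyl]-2-methylbut-3-en-2-olate | [Cs+].[O-]C(C)(C)/C=C\c1cc(Br)c(OCOC)cc1F | intermediate
14 | 6-bromo-7-(methoxymethoxy)-2,2-dimethyl-2H-chromene | COCOc1cc2OC(C)(C)C=Cc2cc1Br | intermediate
15 | 2-[7-(methoxymethoxy)-2,2-dimethyl-2H-chromen-6-yl]-4,4,5,5-tetramethyl-1,3,2-dioxaborolane | COCOc1cc2OC(C)(C)C=Cc2cc1B1OC(C)(C)C(C)(C)O1 | intermediate
16 | 1-(2,4,6-trihydroxyphenyl)ethan-1-one | CC(=O)c1c(O)cc(O)cc1O | starting material
17 | 1-[2,4-bis(benzyloxy)-6-hydroxyphenyl]ethan-1-one | CC(=O)c1c(O)cc(OCc2ccccc2)cc1OCc1ccccc1 | intermediate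
18 | 1-[4,6-bis(benzyloxy)-2-hydroxy-3-iodophenyl]ethan-1-one | CC(=O)c1c(O)c(I)c(OCc2ccccc2)cc1OCc1ccccc1 | intermediate
19 | 1-[4,6-bis(benzyloxy)-3-iodo-2-(methoxymethoxy)phenyl]ethan-1-one | CC(=O)c1c(OCOC)c(I)c(OCc2ccccc2)cc1OCc1ccccc1 | intermediate
20 | 2-methylbut-3-yn-2-ol | CC(C)(O)C#C | starting material
21 | 1-[4,6-bis(benzyloxy)-3-(3-hydroxy-3-methylbut-1-yn-1-yl)-2-(methoxymethoxy)phenyl]ethan-1-one | CC(=O)c1c(OCOC)c(C#CC(C)(C)O)c(OCc2ccccc2)cc1OCc1ccccc1 | intermediate
22 | 1-[4,6-dihydroxy-3-(3-hydroxy-3-methylbutyl)-2-(methoxymethoxy)phenyl]ethan-1-one | CC(=O)c1c(OCOC)c(CCC(C)(C)O)c(O)cc1O | intermediate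
23 | 1-[6-hydroxy-3-(3-hydroxy-3-methylbutyl)-2,4-bis(methoxymethoxy)phenyl]ethan-1-one | CC(=O)c1c(OCOC)c(CCC(C)(C)O)c(OCOC)cc1O | intermediate
24 | (E)-3-(dimethylamino)-1-[6-hydroxy-3-(3-hydroxy-3-methylbutyl)-2,4-bis(methoxymethoxy)phenyl]prop-2-en-1-one | CN(C)/C=C/C(=O)c1c(OCOC)c(CCC(C)(C)O)c(OCOC)cc1O | intermediate
25 | 6-(3-hydroxy-3-methylbutyl)-3-iodo-5,7-bis(methoxymethoxy)-4H-chromen-4-one | COCOc1cc2occ(I)c(=O)c2c(OCOC)c1CCC(C)(C)O | intermediate
26 | 6-(3-hydroxy-3-methylbutyl)-5,7-bis(methoxymethoxy)-3-[7-(methoxymethoxy)-2,2-dimethyl-2H-chromen-6-yl]-4H-chromen-4-one | COCOc1cc2OC(C)(C)C=Cc2cc1-c1coc2cc(OCOC)c(CCC(C)(C)O)c(OCOC)c2c1=O | intermediate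
27 | 5,7-dihydroxy-3-(7-hydroxy-2,2-dimethyl-2H-chromen-6-yl)-6-(3-hydroxy-3-methylbutyl)-4H-chromen-4-one | CC(C)(O)CCc1c(O)cc2occ(-c3cc4c(cc3O)OC(C)(C)C=C4)c(=O)c2c1O | target

**Step count and risks**
Total: 19 steps. Longest linear sequence: 10 steps (16 to 27 through steps 10–19); the B-ring branch from 1 is 9 steps.

Steps most likely to fail:

1. Step 8. The Wittig stage may give too little of the Z olefin (the E olefin cannot reach the C–F carbon and is lost), and substitution of fluoride on the electron-rich ring may be slow at a temperature the aryl bromide tolerates. Fallback (the same two bonds made stepwise, with the geometry enforced by ring closure): it sets out from 3 and 7. Deprotonation of 7 with KHMDS gives potassium 2-methylbut-3-en-2-olate F1, which should displace the aldehyde-activated ortho fluoride of 3 (SNAr, THF/DMF, 0 °C to rt) to give 5-bromo-4-(methoxymethoxy)-2-[(2-methylbut-3-en-2-yl)oxy]benzaldehyde F2. Wittig methylenation (Ph3P=CH2, THF, 0 °C) gives 1-bromo-5-ethenyl-2-(methoxymethoxy)-4-[(2-methylbut-3-en-2-yl)oxy]benzene F3. Ring-closing metathesis with the second-generation ruthenium benzylidene catalyst (CH2Cl2, 40 °C, kept well below the temperature of aromatic Claisen rearrangement) closes the C3=C4 bond with loss of ethene and returns to the route at 14.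

2. Step 19. Prolonged exposure to protic acid may ionise the tertiary alcohol (cyclisation onto a neighbouring phenol, or methyl ether formation) or protonate the chromene olefin before the last MOM group is gone. Fallback (non-protic unmasking through silyl ethers): it sets out from 26. TMSOTf with 2,2'-bipyridyl (CH2Cl2, 0 °C) should exchange the three aryl MOM acetals for aryl silyl ethers and silylate the tertiary alcohol, giving 3-{2,2-dimethyl-7-[(trimethylsilyl)oxy]-2H-chromen-6-yl}-6-{3-methyl-3-[(trimethylsilyl)oxy]butyl}-5,7-bis[(trimethylsilyl)oxy]-4H-chromen-4-one F4. K2CO3 in MeOH at rt then cleaves the four O–Si bonds and returns to the route at 27.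

3. Step 18. The electron-rich ortho-alkoxy boronate may protodeboronate, the γ-pyrone may be opened by aqueous base, and transmetalation between two hindered partners may be slow. Fallback (base-free Negishi coupling): it sets out from 14 and 25. Bromine–lithium exchange on 14 (n-BuLi, THF, −78 °C) gives [7-(methoxymethoxy)-2,2-dimethyl-2H-chromen-6-yl]lithium F5, and ZnCl2 converts it into chlorido[7-(methoxymethoxy)-2,2-dimethyl-2H-chromen-6-yl]zinc F6. Coupling of F6 (in excess, to allow for the free tertiary hydroxyl of 25) with 25 under Pd2(dba)3/SPhos in THF at 50 °C returns to the route at 26.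

**Further compounds**
F1 | step 8 | potassium 2-methylbut-3-en-2-olate | [K+].[O-]C(C)(C)C=C
F2 | step 8 | 5-bromo-4-(methoxymethoxy)-2-[(2-methylbut-3-en-2-yl)oxy]benzaldehyde | O=Cc1cc(Br)c(OCOC)cc1OC(C)(C)C=C
F3 | step 8 | 1-bromo-5-ethenyl-2-(methoxymethoxy)-4-[(2-methylbut-3-en-2-yl)oxy]benzene | C=Cc1cc(Br)c(OCOC)cc1OC(C)(C)C=C
F4 | step 19 | 3-{2,2-dimethyl-7-[(trimethylsilyl)oxy]-2H-chromen-6-yl}-6-{3-methyl-3-[(trimethylsilyl)oxy]butyl}-5,7-bis[(trimethylsilyl)oxy]-4H-chromen-4-one | C[Si](C)(C)OC(C)(C)CCc1c(O[Si](C)(C)C)cc2occ(-c3cc4C=CC(C)(C)Oc4cc3O[Si](C)(C)C)c(=O)c2c1O[Si](C)(C)C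
F5 | step 18 | [7-(methoxymethoxy)-2,2-dimethyl-2H-chromen-6-yl]lithium | COCOc1cc2OC(C)(C)C=Cc2cc1[Li]
F6 | step 18 | chlorido[7-(methoxymethoxy)-2,2-dimethyl-2H-chromen-6-yl]zinc | COCOc1cc2OC(C)(C)C=Cc2cc1[Zn]Cl
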